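The cyclohexene ring (C1, C14, C13, C12, C11, C15; verticillane numbering, see remark) shares its tetrasubstituted C11=C12 alkene with the butenolide and is spanned from C1 to C11 by the twelve-membered ring. This bicyclo[9.3.1] bridgehead-alkene core is the retron of a type 2 intramolecular Diels–Alder reaction. One cycloaddition of open-chain lactone 21 joins C13–C14 and C1–C15. It closes both carbocycles and creates quaternary C15, the C1 stereocentre and the butenolide alkene. The 4π partner is a 3-methylene-4-isopropylidene butanolide. The 2π partner is the terminal vinyl of an (E)-dienone, whose C4 carbonyl activates vinylogously and later becomes the exocyclic methylene.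

Key step: step 11

Remark (numbering used throughout): C1 = ring CH next to CMe2; C2, C3 = CH2; C4 (=C20H2); C5 = CH2; C6 = CH(OAc); C7=C8 (C19 methyl); C9 = CH2; C10 = lactone O–CH; C11=C12; C13, C14 = CH2; C15 = CMe2 (C16, C17); C18 = lactone C=O.

Step 1
Reactants: 1 3-methylbut-2-enal
Product: 3 2-bromo-3-methylbut-2-enal, via 2,3-dibromo-3-methylbutanal 2 (not isolated)
Conditions: Br2, CH2Cl2, −78 to 0 °C; then Et3N, 0 °C to rt
Reagents that add atoms: bromine BrBr
Why: Bromination–dehydrobromination: Br2 adds to the enal alkene and Et3N removes the acidic α-hydrogen with E1cB loss of the tertiary bromide, which leaves the α-bromo enal without any stereocentre.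

Step 2
Reactants: 3 2-bromo-3-methylbut-2-enal; 4 ethynyltriisopropylsilane
Product: 5 3-methyl-2-[(triisopropylsilyl)ethynyl]but-2-enal
Conditions: PdCl2(PPh3)2 (cat.), CuI (cat.), Et3N, THF, rt
Reagents that add atoms: none
Why: Sonogashira coupling: the electron-poor α-bromo enal adds readily to zerovalent palladium, the symmetric isopropylidene end raises no alkene geometry issue, and the bulky silyl cap later shields this alkyne.

Step 3
Reactants: 5 3-methyl-2-[(triisopropylsilyl)ethynyl]but-2-enal; 6 allenylboronic acid pinacol ester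
Product: 8 (4R)-2-methyl-3-[(triisopropylsilyl)ethynyl]hept-2-en-6-yn-4-ol, via pinacol borate ester 7 (not isolated)
Conditions: (R)-TRIP phosphoric acid (10 mol%), 4 Å MS, PhMe, −20 °C to rt; aqueous work-up
Reagents that add atoms: none
Why: Chiral phosphoric acid catalysed propargylboration through a closed six-membered SE2' transition state, in which (R)-TRIP activates the boronate and directs attack to the Re face of the aldehyde, setting C10 as R.

Step 4
Reactants: 8 (4R)-2-methyl-3-[(triisopropylsilyl)ethynyl]hept-2-en-6-yn-4-ol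
Product: 11 (2E,5R)-3,7-dimethyl-6-[(triisopropylsilyl)ethynyl]octa-2,6-diene-1,5-diol, via vinylalane 9 (not isolated), via lithium alanate 10 (not isolated)
Conditions: AlMe3 (4 equiv), Cp2ZrCl2 (0.3 equiv), CH2Cl2, 0 °C to rt; n-BuLi, THF–hexane, −78 to 0 °C; (CH2O)n, rt; Rochelle salt work-up
Reagents that add atoms: trimethylaluminium C[Al](C)C; formaldehyde (from paraformaldehyde) C=O
Why: Negishi zirconium-catalysed carboalumination: syn addition of Me–Al to the terminal alkyne puts methyl on C8 and aluminium on C7 (E alkene), the silyl-capped conjugated alkyne is too hindered to compete, and the alanate is hydroxymethylated with retention of geometry.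

Step 5
Reactants: 11 (2E,5R)-3,7-dimethyl-6-[(triisopropylsilyl)ethynyl]octa-2,6-diene-1,5-diol
Product: 12 (2E,5R)-6-ethynyl-3,7-dimethylocta-2,6-diene-1,5-diol
Conditions: TBAF, THF, 0 °C to rt
Reagents that add atoms: none
Why: Fluoride-induced protodesilylation of the alkynylsilane, with nothing else in the diol being fluoride-labile.

Step 6
Reactants: 12 (2E,5R)-6-ethynyl-3,7-dimethylocta-2,6-diene-1,5-diol
Product: 13 (2E,5R)-6-ethynyl-5-hydroxy-3,7-dimethylocta-2,6-dienal
Conditions: TEMPO (10 mol%), PhI(OAc)2 (1.1 equiv), CH2Cl2, rt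
Reagents that add atoms: none
Why: Oxoammonium (TEMPO) oxidation is selective for the unhindered primary allylic alcohol over the hindered secondary C10 carbinol and does not isomerise the E alkene.

Step 7
Reactants: 13 (2E,5R)-6-ethynyl-5-hydroxy-3,7-dimethylocta-2,6-dienal
Product: 14 (2E)-3-methyl-4-[(2R)-4-methylidene-5-oxo-3-(propan-2-ylidene)oxolan-2-yl]but-2-enal
Conditions: PdCl2 (5 mol%), PPh3 (10 mol%), SnCl2 (5 mol%), CO (7 bar), BHT, MeCN, 65 °C
Reagents that add atoms: carbon monoxide [C-]#[O+]
Why: Palladium-catalysed cyclocarbonylation of a homopropargylic alcohol: the alkoxycarbonylpalladium species formed from the C10 hydroxyl and CO adds syn across the alkyne in 5-exo fashion, and protonolysis releases the α-methylene lactone with C10 untouched.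

Step 8
Reactants: 15 acrolein; 16 1-(triphenylphosphoranylidene)propan-2-one
Product: 17 (3E)-hexa-3,5-dien-2-one
Conditions: CH2Cl2, rt; distilled and used fresh
Reagents that add atoms: none
Why: Wittig reaction of a stabilised ylide, which should give the E enone.

Step 9
Reactants: 17 (3E)-hexa-3,5-dien-2-one; 14 (2E)-3-methyl-4-[(2R)-4-methylidene-5-oxo-3-(propan-2-ylidene)oxolan-2-yl]but-2-enal
Product: 20 (3E,7S,8E)-7-hydroxy-9-methyl-10-[(2R)-4-methylidene-5-oxo-3-(propan-2-ylidene)oxolan-2-yl]deca-1,3,8-trien-5-one, via boron enolate 18 (not isolated), via boron aldolate 19 (not isolated)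
Conditions: (+)-Ipc2BCl, Et3N, Et2O, 0 °C; then 14, −78 to −20 °C; pH 7 buffer–MeOH, SiO2 (no peroxide)
Reagents that add atoms: none
Why: Reagent-controlled boron aldol reaction of a methyl ketone with an enal: kinetic enolisation at the methyl group and attack of the (+)-Ipc2B enolate on the Si face of the aldehyde set C6 as S, the boron enolate leaves the α-methylene lactone alone, and the minor C6 epimer is a diastereomer (C10 is fixed) that chromatography removes.

Step 10
Reactants: 20 (3E,7S,8E)-7-hydroxy-9-methyl-10-[(2R)-4-methylidene-5-oxo-3-(propan-2-ylidene)oxolan-2-yl]deca-1,3,8-trien-5-one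
Product: 21 (3E,7S,8E)-9-methyl-10-[(2R)-4-methylidene-5-oxo-3-(propan-2-ylidene)oxolan-2-yl]-5-oxodeca-1,3,8-trien-7-yl acetate
Conditions: Ac2O, pyridine, CH2Cl2, 0 °C
Reagents that add atoms: acetic anhydride CC(=O)OC(C)=O
Why: O-acylation under weakly basic, cold conditions installs the final acetate with retention at C6 and blocks oxa-Michael addition of the hydroxyl to the dienone, while the absence of strong base avoids E1cB loss of acetate.

Step 11
Reactants: 21 (3E,7S,8E)-9-methyl-10-[(2R)-4-methylidene-5-oxo-3-(propan-2-ylidene)oxolan-2-yl]-5-oxodeca-1,3,8-trien-7-yl acetate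
Product: 22 (2E,7E)-6-acetoxy-4-oxo-20-norverticilla-2,7,11-trien-18,10-olide (1S 6S 10R; same spatial arrangement at C1 as in 24)
Conditions: degassed PhMe (0.5 mM, slow addition), BHT, 110 °C
Reagents that add atoms: none
Why: Concerted but strongly asynchronous [4+2] cycloaddition (type 2 intramolecular Diels–Alder reaction, tether on C11 of the diene): the unhindered termini C13 and C14 bond first, because this places the developing radical character on the C12–C11–C15 allyl unit (carbonyl on C12, two methyls on C15) and on the C1–C2–C3–C4=O oxapentadienyl unit, and C1–C15 closes late. The closest known reactions are the para-selective dimerisation of 2-alkoxycarbonyl-1,3-dienes (which likewise joins two acceptor β-carbons), the use of the terminal double bond of 1-acyl dienes as dienophile, and type 2 intramolecular Diels–Alder closures of bicyclo[n.3.1] bridgehead alkenes. The cyclohexene is closed by suprafacial 4π+2π addition to the lactone-locked s-cis diene, and the twelve-membered ring is closed in the same event as the 1,3-bridge between C1 and C11. C1 is the only new stereocentre: C9 leaves C10 on one face of the planar diene lactone, and the nine-atom tether with two E alkenes can reach only that face with C2 endo, so C2 and C9 end up on the same face of the fused ring plane as in the target; C15 becomes quaternary without stereochemistry. The step needs site selectivity (C14=C1 over C2=C3 and C7=C8), secured by sterics and by the largest LUMO coefficient at C14. It also needs periselectivity, secured because the other pairing (dienone as 4π, C12=C13 as 2π) would demand a ten- or eleven-membered ring with an E alkene and a congested spiro centre, and it needs suppression of dimerisation, secured by high dilution and BHT.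

Step 12
Reactants: 22 (2E,7E)-6-acetoxy-4-oxo-20-norverticilla-2,7,11-trien-18,10-olide
Product: 23 (7E)-6-acetoxy-4-oxo-20-norverticilla-7,11-dien-18,10-olide (1S 6S 10R)
Conditions: [(Ph3P)CuH]6 (0.5 equiv), H2O (5 equiv), degassed PhMe, rt
Reagents that add atoms: none
Why: Copper hydride conjugate reduction (Stryker reagent): hydride goes to C2 of the only accessible enone and water protonates the copper enolate, while the tetrasubstituted butenolide, the isolated alkenes, the ketone and the acetate are inert.

Step 13
Reactants: 23 (7E)-6-acetoxy-4-oxo-20-norverticilla-7,11-dien-18,10-olide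
Product: 24 CNP0289913.1 (1R,6S,7E,10R)-6-acetoxyverticilla-4(20),7,11-trien-18,10-olide
Conditions: Zn, CH2Br2, TiCl4 (reagent pre-formed and aged in THF, −40 to 5 °C); then 23, CH2Cl2, 0 °C to rt
Reagents that add atoms: dibromomethane BrCBr
Why: Takai–Lombardo methylenation: the non-basic zinc–titanium gem-dimetallic reagent attacks ketones but not esters or lactones, so β-elimination of the acetate and epimerisation at C10 should be avoided.

Compound list
1 | 3-methylbut-2-enal | CC(C)=CC=O | starting material
2 | 2,3-dibromo-3-methylbutanal | CC(C)(Br)C(Br)C=O | intermediate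
3 | 2-bromo-3-methylbut-2-enal | CC(C)=C(Br)C=O | intermediate
4 | ethynyltriisopropylsilane | C#C[Si](C(C)C)(C(C)C)C(C)C | starting material
5 | 3-methyl-2-[(triisopropylsilyl)ethynyl]but-2-enal | CC(C)=C(C=O)C#C[Si](C(C)C)(C(C)C)C(C)C | intermediate
6 | allenylboronic acid pinacol ester | C=C=CB1OC(C)(C)C(C)(C)O1 | starting material
7 | pinacol borate ester of 8 | C#CC[C@@H](OB1OC(C)(C)C(C)(C)O1)C(=C(C)C)C#C[Si](C(C)C)(C(C)C)C(C)C | intermediate
8 | (4R)-2-methyl-3-[(triisopropylsilyl)ethynyl]hept-2-en-6-yn-4-ol | C#CC[C@@H](O)C(=C(C)C)C#C[Si](C(C)C)(C(C)C)C(C)C | intermediate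
9 | (E)-vinylalane (C7–AlMe2, C10–OAlMe2) | C[Al](C)/C=C(\C)C[C@@H](O[Al](C)C)C(=C(C)C)C#C[Si](C(C)C)(C(C)C)C(C)C | intermediate
10 | lithium butyl(dimethyl)vinylalanate | [Li+].CCCC[Al-](C)(C)/C=C(\C)C[C@@H](O[Al](C)C)C(=C(C)C)C#C[Si](C(C)C)(C(C)C)C(C)C | intermediate
11 | (2E,5R)-3,7-dimethyl-6-[(triisopropylsilyl)ethynyl]octa-2,6-diene-1,5-diol | OC/C=C(\C)C[C@@H](O)C(=C(C)C)C#C[Si](C(C)C)(C(C)C)C(C)C | intermediate
12 | (2E,5R)-6-ethynyl-3,7-dimethylocta-2,6-diene-1,5-diol | OC/C=C(\C)C[C@@H](O)C(=C(C)C)C#C | intermediate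
13 | (2E,5R)-6-ethynyl-5-hydroxy-3,7-dimethylocta-2,6-dienal | O=C/C=C(\C)C[C@@H](O)C(=C(C)C)C#C | intermediate
14 | (2E)-3-methyl-4-[(2R)-4-methylidene-5-oxo-3-(propan-2-ylidene)oxolan-2-yl]but-2-enal | O=C/C=C(\C)C[C@H]1OC(=O)C(=C)C1=C(C)C | intermediate
15 | acrolein | C=CC=O | starting material
16 | 1-(triphenylphosphoranylidene)propan-2-one | CC(=O)C=P(c1ccccc1)(c1ccccc1)c1ccccc1 | starting material
17 | (3E)-hexa-3,5-dien-2-one | CC(=O)/C=C/C=C | intermediate
18 | (+)-diisopinocampheylboron enolate of 17 | C=C/C=C/C(=C)OB([C@H]1C[C@H]2C[C@@H]([C@@H]1C)C2(C)C)[C@H]1C[C@H]2C[C@@H]([C@@H]1C)C2(C)C | intermediate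
19 | boron aldolate of 20 | C=C/C=C/C(=O)C[C@H](OB([C@H]2C[C@H]3C[C@@H]([C@@H]2C)C3(C)C)[C@H]2C[C@H]3C[C@@H]([C@@H]2C)C3(C)C)/C=C(\C)C[C@H]1OC(=O)C(=C)C1=C(C)C | intermediate
20 | (3E,7S,8E)-7-hydroxy-9-methyl-10-[(2R)-4-methylidene-5-oxo-3-(propan-2-ylidene)oxolan-2-yl]deca-1,3,8-trien-5-one | C=C/C=C/C(=O)C[C@H](O)/C=C(\C)C[C@H]1OC(=O)C(=C)C1=C(C)C | intermediate
21 | (3E,7S,8E)-9-methyl-10-[(2R)-4-methylidene-5-oxo-3-(propan-2-ylidene)oxolan-2-yl]-5-oxodeca-1,3,8-trien-7-yl acetate | C=C/C=C/C(=O)C[C@H](OC(C)=O)/C=C(\C)C[C@H]1OC(=O)C(=C)C1=C(C)C | intermediate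
22 | (1S,2E,6S,7E,10R)-6-acetoxy-4-oxo-20-norverticilla-2,7,11-trien-18,10-olide | O=C1/C=C/[C@@H]2CCC3=C([C@@H](C/C(C)=C/[C@@H](OC(C)=O)C1)OC3=O)C2(C)C | intermediate
23 | (1S,6S,7E,10R)-6-acetoxy-4-oxo-20-norverticilla-7,11-dien-18,10-olide | O=C1CC[C@@H]2CCC3=C([C@@H](C/C(C)=C/[C@@H](OC(C)=O)C1)OC3=O)C2(C)C | intermediate
24 | CNP0289913.1, (1R,6S,7E,10R)-6-acetoxyverticilla-4(20),7,11-trien-18,10-olide | C=C1CC[C@@H]2CCC3=C([C@@H](C/C(C)=C/[C@@H](OC(C)=O)C1)OC3=O)C2(C)C | target

Total step count: 13. Longest linear sequence: 12 (steps 1–7 and 9–13).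

Steps most likely to fail

1. Step 11. The cycloaddition may be outrun by the thermal [1,5]-hydrogen shift within the diene (C15 methyl to C13) or by oligomerisation. Three contiguous sp2 atoms (C2–C4) stiffen the tether, which may strain the endo transition state and erode facial control. The fallback keeps the same two-bond closure but uses a stronger dienophile on a more flexible tether.
   - It sets out from 14. Catalytic asymmetric Nozaki–Hiyama–Kishi allylation with 3-chloro-2-(chloromethyl)prop-1-ene (CrCl2, chiral oxazoline-sulfonamide ligand chosen for Si-face attack, Mn, Cp2ZrCl2) should give the C6 (S) allylic chloride alcohol F1.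
   - Ac2O/pyridine should give the chloro acetate F2.
   - CrCl2-mediated allylation of acrolein should give the C2 allylic alcohol F3 (C2 epimers, inconsequential).
   - Dess–Martin periodinane should give the vinyl ketone F4.
   - BF3·OEt2 in CH2Cl2 at low temperature, or gentle heating at high dilution, should close C13–C14 and C1–C15 to the C2 ketone cycloadduct F5.
   - NaBH4 should give the C2 alcohol F6, and 1,1'-thiocarbonyldiimidazole the imidazolylthiocarbonate F7.
   - Barton–McCombie deoxygenation (Bu3SnH, AIBN) comes back to the route at 24.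

2. Step 7. The catalyst may stall on the hindered conjugated enyne, or the diene lactone may oligomerise or isomerise while it is held at 65 °C in the presence of palladium hydride species. The fallback replaces carbonylation by cross-coupling.
   - It sets out from 3. The same (R)-TRIP propargylboration should give the bromo homopropargylic alcohol F8.
   - Carboalumination–hydroxymethylation as in step 4, with the alanate formed at −78 °C so that bromine–lithium exchange does not compete, should give the bromo diol F9.
   - TEMPO/PhI(OAc)2 should give the bromo hydroxy enal F10.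
   - Stille coupling with methyl 2-(tributylstannyl)acrylate (Pd2(dba)3, AsPh3, CuI, NMP) should give the hydroxy diene ester F11.
   - F11 lactonises on silica gel or with PPTS and comes back to the route at 14.

3. Step 13. Lewis-acid-induced β-elimination of the acetate, or sluggish attack on a transannularly shielded ketone, may compete with methylenation. The fallback is a two-step Peterson olefination.
   - It sets out from 23. Me3SiCH2MgCl/CeCl3 in THF at −78 °C should add to the ketone only and give the β-hydroxysilane F12.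
   - HF·pyridine triggers elimination and comes back to the route at 24.

Further compounds
F1 | step 11 | C6 (S) allylic chloride alcohol | ClCC(=C)C[C@H](O)/C=C(\C)C[C@H]1OC(=O)C(=C)C1=C(C)C
F2 | step 11 | chloro acetate | ClCC(=C)C[C@H](OC(C)=O)/C=C(\C)C[C@H]1OC(=O)C(=C)C1=C(C)C
F3 | step 11 | C2 allylic alcohol | C=CC(O)CC(=C)C[C@H](OC(C)=O)/C=C(\C)C[C@H]1OC(=O)C(=C)C1=C(C)C
F4 | step 11 | vinyl ketone | C=CC(=O)CC(=C)C[C@H](OC(C)=O)/C=C(\C)C[C@H]1OC(=O)C(=C)C1=C(C)C
F5 | step 11 | C2 ketone cycloadduct | C=C1CC(=O)[C@@H]2CCC3=C([C@@H](C/C(C)=C/[C@@H](OC(C)=O)C1)OC3=O)C2(C)C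
F6 | step 11 | C2 alcohol | C=C1CC(O)[C@@H]2CCC3=C([C@@H](C/C(C)=C/[C@@H](OC(C)=O)C1)OC3=O)C2(C)C
F7 | step 11 | imidazolylthiocarbonate | C=C1CC(OC(=S)n4ccnc4)[C@@H]2CCC3=C([C@@H](C/C(C)=C/[C@@H](OC(C)=O)C1)OC3=O)C2(C)C
F8 | step 7 | bromo homopropargylic alcohol | C#CC[C@@H](O)C(Br)=C(C)C
F9 | step 7 | bromo diol | OC/C=C(\C)C[C@@H](O)C(Br)=C(C)C
F10 | step 7 | bromo hydroxy enal | O=C/C=C(\C)C[C@@H](O)C(Br)=C(C)C
F11 | step 7 | hydroxy diene ester | O=C/C=C(\C)C[C@@H](O)C(=C(C)C)C(=C)C(=O)OC
F12 | step 13 | β-hydroxysilane | C[Si](C)(C)CC1(O)CC[C@@H]2CCC3=C([C@@H](C/C(C)=C/[C@@H](OC(C)=O)C1)OC3=O)C2(C)C
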